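**Retrosynthetic overview**

1. Target 15 ⇒ dihydroxy lactone 13 by removing the C8 prenyl group (C8 is the only free carbon of the phloroglucinol ring) ⇒ bis(benzyl ether) 10 by masking O5 and O7.
2. Feature: in the chroman-2-one ring, C2 is a single carbonyl carbon between O1 and the C3 methylene, and C3–C4(H)(Ph) on C4a is the hydro form of a 1-phenylvinyl group ortho to the O1 phenol. So 10 ⇒ vinylphenol 8 + CO (9), forming O1–C2, C2–C3 and the C4–H stereocentre in one asymmetric Pd–H cyclocarbonylation.
3. 8 ⇒ iodophenol 6 + 1-phenylvinylboronate 7 (Suzuki–Miyaura); 6 ⇒ phenol 5 by ortho-iodination (its two ortho positions are equivalent).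
4. 5 ⇒ 2,4,6-trihydroxybenzophenone 1 by tosylation of the para OH, benzylation of the two chelated OH, and detosylation. Benzyl ethers are chosen for O5/O7 so the last unmasking is a neutral hydrogenolysis and the lactone is never opened next to a free 5-OH.
5. Ring order: the three benzene rings are bought; the lactone ring is the only ring made, in step 6.

Key step: step 6

Assumption: which hand of the chiral bisphosphine delivers 4R on this diaryl alkene cannot be predicted safely; both hands are commercial, and the route is written for the one that a pilot run shows to give the 4R lactone.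

**Route**

Step 1
Reactants: 1 2,4,6-trihydroxybenzophenone
Product: 2 4-benzoyl-3,5-dihydroxyphenyl 4-methylbenzenesulfonate
Conditions: TsCl (1.05 equiv), K2CO3 (1.2 equiv), acetone, 0 °C to rt
Reagents that add atoms: p-toluenesulfonyl chloride, Cc1ccc(cc1)S(Cl)(=O)=O
Why: The para OH is the only hydroxyl not hydrogen-bonded to the ketone and the most acidic one, so one equivalent of sulfonyl chloride under weak base should give selective O-sulfonylation there (selective phenol tosylation).

Step 2
Reactants: 2 4-benzoyl-3,5-dihydroxyphenyl 4-methylbenzenesulfonate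
Product: 4 4-benzoyl-3,5-bis(benzyloxy)phenyl 4-methylbenzenesulfonate, via mono-benzyl ether 3 (not isolated)
Conditions: BnBr (2.5 equiv), K2CO3 (3 equiv), Bu4NI (cat.), DMF, 60 °C
Reagents that add atoms: benzyl bromide, BrCc1ccccc1
Why: Williamson etherification, in which the two chelated ortho hydroxyls are alkylated one after the other under forcing carbonate/DMF conditions while the aryl tosylate is inert to carbonate in the absence of hydroxide.

Step 3
Reactants: 4 4-benzoyl-3,5-bis(benzyloxy)phenyl 4-methylbenzenesulfonate
Product: 5 [2,6-bis(benzyloxy)-4-hydroxyphenyl](phenyl)methanone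
Conditions: KOH (5 equiv), 1,4-dioxane/H2O 3:1, 90 °C; then 1 M HCl
Reagents that add atoms: none
Why: Aryl sulfonate hydrolysis, in which hydroxide attacks sulfur and expels the para-acyl phenoxide, with benzyl ethers and the non-enolisable diaryl ketone stable to aqueous base and no alcohol co-solvent present that could form an alkylating sulfonate ester.

Step 4
Reactants: 5 [2,6-bis(benzyloxy)-4-hydroxyphenyl](phenyl)methanone
Product: 6 [2,6-bis(benzyloxy)-4-hydroxy-3-iodophenyl](phenyl)methanone
Conditions: NIS (1.0 equiv), MeCN, 0 °C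
Reagents that add atoms: N-iodosuccinimide, O=C1CCC(=O)N1I
Why: Electrophilic aromatic iodination directed by the free phenol to its two equivalent ortho positions, where one equivalent at low temperature should stop at the mono-iodide because the first iodine deactivates and crowds the ring.

Step 5
Reactants: 6 [2,6-bis(benzyloxy)-4-hydroxy-3-iodophenyl](phenyl)methanone; 7 4,4,5,5-tetramethyl-2-(1-phenylvinyl)-1,3,2-dioxaborolane (1.5 equiv)
Product: 8 [2,6-bis(benzyloxy)-4-hydroxy-3-(1-phenylvinyl)phenyl](phenyl)methanone
Conditions: Pd(OAc)2 (5 mol %), SPhos (10 mol %), K3PO4 (3 equiv), 1,4-dioxane/H2O 5:1, 80 °C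
Reagents that add atoms: none
Why: Suzuki–Miyaura coupling of an ortho-iodophenol with an α-substituted vinylboronate, where the bulky electron-rich biarylphosphine supports oxidative addition and transmetalation at the di-ortho-substituted iodide and the free phenol is tolerated under phosphate base.

Step 6
Reactants: 8 [2,6-bis(benzyloxy)-4-hydroxy-3-(1-phenylvinyl)phenyl](phenyl)methanone; 9 carbon monoxide
Product: 10 (R)-6-benzoyl-5,7-bis(benzyloxy)-4-phenylchroman-2-one
Conditions: Pd(OAc)2 (5 mol %), (R,R)- or (S,S)-DIOP (6 mol %, hand fixed by pilot run), CO/H2 1:1 (40 bar), CH2Cl2, 100 °C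
Reagents that add atoms: none
Why: A bisphosphine palladium hydride, formed from Pd(0) under CO/H2, adds across the 1,1-diarylethylene with hydrogen to the diaryl carbon (future C4) and palladium to the terminal CH2; CO then inserts into the primary alkyl–Pd bond (C2–C3) and the ortho phenol captures the acyl–Pd (O1–C2), returning the hydride. The closest known reaction type is the palladium-catalysed cyclocarbonylation (intramolecular hydroaryloxycarbonylation) of 2-(1-substituted vinyl)phenols to 4-substituted 3,4-dihydrocoumarins, which has asymmetric variants with chiral bisphosphines. The lactone ring closes by 6-exo-trig attack of the phenol oxygen on the acyl-palladium carbon, equivalent to C–O reductive elimination from an aryloxy(acyl)palladium chelate. The C4 stereocentre is created when hydride is delivered to one alkene face, and it is controlled by the chiral bisphosphine, which distinguishes the coplanar phenyl group from the twisted, di-ortho-substituted aryl ring whose phenol can bind palladium; because hydropalladation is reversible, the ligand can also select at CO insertion and acyl capture. The step needs anti-Markovnikov regioselectivity (six-membered lactone, not the quaternary 3-methyl-3-phenylbenzofuranone), and the substrate secures it because palladium at the tertiary, doubly benzylic carbon is too crowded to persist or insert CO. Benzyl ethers and the twisted benzophenone carbonyl should be inert to a homogeneous phosphine–palladium hydride under CO.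

Step 7
Reactants: 10 (R)-6-benzoyl-5,7-bis(benzyloxy)-4-phenylchroman-2-one
Product: 13 (R)-6-benzoyl-5,7-dihydroxy-4-phenylchroman-2-one, via 5-O-benzyl mono-ether 11 (not isolated), via 7-O-benzyl mono-ether 12 (not isolated)
Conditions: H2 (1 atm), 10% Pd/C, EtOAc, rt, stopped after uptake of 2 equiv
Reagents that add atoms: none
Why: Catalytic hydrogenolysis of both aryl benzyl ethers in a neutral, non-nucleophilic medium, so the lactone is not opened and cannot re-close on the freed 5-OH, while the di-ortho-substituted, hydrogen-bonded benzophenone carbonyl is reduced far more slowly and C4, which carries no heteroatom, is untouched.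

Step 8
Reactants: 13 (R)-6-benzoyl-5,7-dihydroxy-4-phenylchroman-2-one; 14 prenyl bromide (1.1 equiv)
Product: 15 (R)-6-benzoyl-5,7-dihydroxy-8-(3-methylbut-2-en-1-yl)-4-phenylchroman-2-one
Conditions: DBU (1.1 equiv), THF, 0 °C to rt; then dilute HCl
Reagents that add atoms: none
Why: C-alkylation of an acylphloroglucinol-type phenoxide by an allylic bromide at C8, the only unsubstituted ring carbon (ortho to O7, para to O5), favoured because both hydroxyls are hydrogen-bonded to the benzoyl carbonyl, and run with an anhydrous amidine base that should neither open the lactone nor remove the C4 proton.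

**Compound list**

1 | 2,4,6-trihydroxybenzophenone | O=C(c1ccccc1)c1c(O)cc(O)cc1O | starting material
2 | 4-benzoyl-3,5-dihydroxyphenyl 4-methylbenzenesulfonate | O=C(c1ccccc1)c1c(O)cc(OS(=O)(=O)c2ccc(C)cc2)cc1O | intermediate
3 | 4-benzoyl-3-(benzyloxy)-5-hydroxyphenyl 4-methylbenzenesulfonate (mono-benzyl ether, not isolated) | O=C(c1ccccc1)c1c(OCc2ccccc2)cc(OS(=O)(=O)c2ccc(C)cc2)cc1O | intermediate
4 | 4-benzoyl-3,5-bis(benzyloxy)phenyl 4-methylbenzenesulfonate | O=C(c1ccccc1)c1c(OCc2ccccc2)cc(OS(=O)(=O)c2ccc(C)cc2)cc1OCc1ccccc1 | intermediate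
5 | [2,6-bis(benzyloxy)-4-hydroxyphenyl](phenyl)methanone | O=C(c1ccccc1)c1c(OCc2ccccc2)cc(O)cc1OCc1ccccc1 | intermediate
6 | [2,6-bis(benzyloxy)-4-hydroxy-3-iodophenyl](phenyl)methanone | O=C(c1ccccc1)c1c(OCc2ccccc2)cc(O)c(I)c1OCc1ccccc1 | intermediate
7 | 4,4,5,5-tetramethyl-2-(1-phenylvinyl)-1,3,2-dioxaborolane | C=C(B1OC(C)(C)C(C)(C)O1)c1ccccc1 | starting material
8 | [2,6-bis(benzyloxy)-4-hydroxy-3-(1-phenylvinyl)phenyl](phenyl)methanone | C=C(c1ccccc1)c1c(O)cc(OCc2ccccc2)c(C(=O)c2ccccc2)c1OCc1ccccc1 | intermediate
9 | carbon monoxide | [C-]#[O+] | starting material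
10 | (R)-6-benzoyl-5,7-bis(benzyloxy)-4-phenylchroman-2-one | c1c(OCc3ccccc3)c(C(=O)c3ccccc3)c(OCc3ccccc3)c2c1OC(=O)C[C@@H]2c1ccccc1 | intermediate
11 | (R)-6-benzoyl-5-(benzyloxy)-7-hydroxy-4-phenylchroman-2-one (5-O-benzyl mono-ether, not isolated) | c1c(O)c(C(=O)c3ccccc3)c(OCc3ccccc3)c2c1OC(=O)C[C@@H]2c1ccccc1 | intermediate
12 | (R)-6-benzoyl-7-(benzyloxy)-5-hydroxy-4-phenylchroman-2-one (7-O-benzyl mono-ether, not isolated) | c1c(OCc3ccccc3)c(C(=O)c3ccccc3)c(O)c2c1OC(=O)C[C@@H]2c1ccccc1 | intermediate
13 | (R)-6-benzoyl-5,7-dihydroxy-4-phenylchroman-2-one | c1c(O)c(C(=O)c3ccccc3)c(O)c2c1OC(=O)C[C@@H]2c1ccccc1 | intermediate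
14 | prenyl bromide (1-bromo-3-methylbut-2-ene) | CC(C)=CCBr | starting material
15 | (R)-6-benzoyl-5,7-dihydroxy-8-(3-methylbut-2-en-1-yl)-4-phenylchroman-2-one | CC(C)=CCc1c(O)c(C(=O)c2ccccc2)c(O)c2c1OC(=O)C[C@@H]2c1ccccc1 | target

**Step count and risks**

Total step count: 8. Longest linear sequence: 8 steps (from 1).

Steps most likely to fail:

1. Step 6. Enantiocontrol may erode through reversible hydropalladation, and reduction or acid-type dimerisation of the diaryl alkene may compete with carbonylation. The fallback sets out from phenol 5 and returns at lactone 10, replacing steps 4 to 6.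
   - Ortho-formylation of 5 (MgCl2, Et3N, paraformaldehyde, MeCN, reflux) should give 3-benzoyl-2,4-bis(benzyloxy)-6-hydroxybenzaldehyde F1.
   - Wittig olefination with ethyl (triphenylphosphoranylidene)acetate in refluxing N,N-diethylaniline should pass through ethyl (Z)-3-[3-benzoyl-2,4-bis(benzyloxy)-6-hydroxyphenyl]acrylate F2, which lactonises in the flask to 6-benzoyl-5,7-bis(benzyloxy)-2H-chromen-2-one F3.
   - Rhodium-catalysed asymmetric 1,4-addition of phenylboronic acid (Rh(acac)(C2H4)2, SEGPHOS of the hand giving 4R, dioxane/H2O, 60 °C; Hayashi–Miyaura reaction) would then set C4 and give 10.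

2. Step 8. Alkylation on oxygen may compete with alkylation on carbon, and a second alkylation may follow. The fallback sets out from 13 and returns at target 15.
   - Allyl bromide with K2CO3 in acetone should give the ether at the less hindered hydroxyl, (R)-7-(allyloxy)-6-benzoyl-5-hydroxy-4-phenylchroman-2-one F4, possibly with some (R)-5-(allyloxy)-6-benzoyl-7-hydroxy-4-phenylchroman-2-one F5.
   - Heating in N,N-diethylaniline at about 180 °C should move allyl to C8 from either ether (ortho Claisen from F4, Claisen–Cope para migration from F5), giving (R)-8-allyl-6-benzoyl-5,7-dihydroxy-4-phenylchroman-2-one F6.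
   - Cross-metathesis of F6 with excess 2-methylbut-2-ene (Grubbs second-generation catalyst, CH2Cl2, 40 °C) would turn allyl into prenyl and give 15.

3. Step 5. Transmetalation at the crowded iodide may be slow, so that protodeiodination and protodeboronation take over. The fallback sets out from phenol 5 and returns at vinylphenol 8, bypassing iodide 6: a Lewis acid catalysed Markovnikov hydroarylation of phenylacetylene (In(OTf)3, 10 mol %, 1,2-dichloroethane, 60 °C) would add the phenol ortho C–H across the alkyne to give 8 directly. It makes no new compound (F0).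

**Further compounds**

F1 | step 6 | 3-benzoyl-2,4-bis(benzyloxy)-6-hydroxybenzaldehyde | O=Cc1c(O)cc(OCc2ccccc2)c(C(=O)c2ccccc2)c1OCc1ccccc1
F2 | step 6 | ethyl (Z)-3-[3-benzoyl-2,4-bis(benzyloxy)-6-hydroxyphenyl]acrylate | CCOC(=O)/C=C\c1c(O)cc(OCc2ccccc2)c(C(=O)c2ccccc2)c1OCc1ccccc1
F3 | step 6 | 6-benzoyl-5,7-bis(benzyloxy)-2H-chromen-2-one | O=C1C=Cc2c(O1)cc(OCc1ccccc1)c(C(=O)c1ccccc1)c2OCc1ccccc1
F4 | step 8 | (R)-7-(allyloxy)-6-benzoyl-5-hydroxy-4-phenylchroman-2-one | c1c(OCC=C)c(C(=O)c3ccccc3)c(O)c2c1OC(=O)C[C@@H]2c1ccccc1
F5 | step 8 | (R)-5-(allyloxy)-6-benzoyl-7-hydroxy-4-phenylchroman-2-one | c1c(O)c(C(=O)c3ccccc3)c(OCC=C)c2c1OC(=O)C[C@@H]2c1ccccc1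
F6 | step 8 | (R)-8-allyl-6-benzoyl-5,7-dihydroxy-4-phenylchroman-2-one | C=CCc1c(O)c(C(=O)c2ccccc2)c(O)c2c1OC(=O)C[C@@H]2c1ccccc1
F0 | step 5 | none | none
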